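## Retrosynthetic overview

1. Cespitularin K (24) comes from oxidation of hydroxy enone 23, which comes from a transannular Piancatelli rearrangement (conrotatory 4π-electrocyclisation) of the macrocyclic furylcarbinol ether 21; the cyclopentenone ring is formed last.
2. 21 comes from methylenation of ketone 20, whose 13-membered ring is closed by a macro-aldol (CH2–CH(OAc) bond) of the methyl ketone/enal 17.
3. 17 comes from the α-lithiated 3,4-fused furan 10 and the C5 enal 13 (furan–carbinol bond).
4. 10 comes from annulation of ring A onto the (R)-limonene-derived keto aldehyde 3 with fumaraldehyde monoacetal 4 (radical–polar crossover), followed by aromatisation to the furan.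
5. Order of ring formation: ring A, then furan, then the 13-membered carbocycle, then the cyclopentenone (which converts the 13-ring into the bridged 12-ring).

Assumption: commercial (+)-limonene 1,2-oxide (cis/trans mixture, 4R) is the chiral starting material; centres that are destroyed later (three ring centres of 5 and 6, the ring carbon bearing the acetal in 7 and 8, the silyloxy carbon of 16 to 21) are carried as epimer mixtures and left unspecified in the SMILES.

## Route

Step 1
Reactants: 1 (+)-limonene 1,2-oxide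
Product: 3 (3R)-6-oxo-3-(prop-1-en-2-yl)heptanal, via limonene-1,2-diol 2 (not isolated)
Conditions: H5IO6, THF/H2O, 0 °C → rt
Reagents that add atoms: water, O
Why: Periodic acid hydrolyses the epoxide and cleaves the resulting vicinal diol (Malaprade glycol cleavage) without touching the isopropenyl group, so the limonene stereocentre is carried over unchanged.

Step 2
Reactants: 3 (3R)-6-oxo-3-(prop-1-en-2-yl)heptanal; 4 (2E)-4,4-dimethoxybut-2-enal
Product: 5 (4R)-2-(dimethoxymethyl)-6-hydroxy-3,3-dimethyl-4-(3-oxobutyl)cyclohexane-1-carbaldehyde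
Conditions: 4 (3 equiv), Fe(acac)3 (0.3 equiv), PhSiH3 (2.5 equiv), EtOH/(CH2OH)2 (5:1), 0 °C → rt
Reagents that add atoms: none
Why: Hydrogen-atom transfer from an iron hydride to the isopropenyl group gives a tertiary radical that adds to the enal (Giese addition), and the resulting iron enolate closes ring A by intramolecular aldol addition to the aldehyde (radical–polar crossover annulation); the radical path cannot epimerise the neighbouring limonene-derived centre, and the three new centres are uncontrolled and erased in steps 3 to 5.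

Step 3
Reactants: 5 (4R)-2-(dimethoxymethyl)-6-hydroxy-3,3-dimethyl-4-(3-oxobutyl)cyclohexane-1-carbaldehyde
Product: 7 (4R)-6-(dimethoxymethyl)-5,5-dimethyl-4-(3-oxobutyl)cyclohex-1-ene-1-carbaldehyde, via mesylate 6 (not isolated)
Conditions: MsCl, Et3N, CH2Cl2, 0 °C → rt
Reagents that add atoms: none
Why: Mesylation of the β-hydroxy aldehyde and E1cB elimination give the conjugated enal.

Step 4
Reactants: 7 (4R)-6-(dimethoxymethyl)-5,5-dimethyl-4-(3-oxobutyl)cyclohex-1-ene-1-carbaldehyde
Product: 8 4-[(1R)-5-(dimethoxymethyl)-4-(hydroxymethyl)-6,6-dimethylcyclohex-3-en-1-yl]butan-2-one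
Conditions: NaBH4, MeOH/CH2Cl2 (1:1), −78 °C
Reagents that add atoms: none
Why: At −78 °C borohydride reduces the aldehyde (1,2-reduction) much faster than the acyclic methyl ketone (chemoselective carbonyl reduction).

Step 5
Reactants: 8 4-[(1R)-5-(dimethoxymethyl)-4-(hydroxymethyl)-6,6-dimethylcyclohex-3-en-1-yl]butan-2-one
Product: 10 (5S)-5-(3,3-dimethoxybutyl)-4,4-dimethyl-4,5,6,7-tetrahydro-2-benzofuran, via furan ketone 9 (not isolated)
Conditions: CSA (5 mol %), CH2Cl2, rt; then HC(OMe)3, MeOH, rt
Reagents that add atoms: trimethyl orthoformate, COC(OC)OC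
Why: Acid-catalysed cyclisation of the γ-hydroxy acetal with loss of two MeOH and a double-bond shift (Paal–Knorr-type furan synthesis) is driven by aromatisation, and the ketone is then masked as its dimethyl ketal for the organolithium step.

Step 6
Reactants: 11 2,2-dimethoxyacetaldehyde; 12 2-(triphenylphosphoranylidene)propanal
Product: 13 (2E)-4,4-dimethoxy-2-methylbut-2-enal
Conditions: PhMe, 70 °C
Reagents that add atoms: none
Why: Wittig olefination with the stabilised formyl ylide gives the (E)-2-methyl enal selectively.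

Step 7
Reactants: 10 (5S)-5-(3,3-dimethoxybutyl)-4,4-dimethyl-4,5,6,7-tetrahydro-2-benzofuran; 13 (2E)-4,4-dimethoxy-2-methylbut-2-enal
Product: 16 tert-butyl{[(2E)-1-[(5S)-5-(3,3-dimethoxybutyl)-4,4-dimethyl-4,5,6,7-tetrahydro-2-benzofuran-1-yl]-4,4-dimethoxy-2-methylbut-2-en-1-yl]oxy}dimethylsilane, via furyllithium 14 (not isolated), via lithium alkoxide 15 (not isolated)
Conditions: n-BuLi, TMEDA, THF, −78 → 0 °C; 13, −78 °C; TBSCl, DMPU, −78 °C → rt
Reagents that add atoms: tert-butyldimethylsilyl chloride, CC(C)(C)[Si](C)(C)Cl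
Why: Directed α-lithiation of the furan takes place at the free position remote from the gem-dimethyl group, and 1,2-addition to the enal followed by O-silylation gives the furylcarbinol ether as a 1:1 mixture at the new carbinol centre, which is erased in step 11.

Step 8
Reactants: 16 bis-acetal silyl ether
Product: 17 (2E)-4-{[tert-butyl(dimethyl)silyl]oxy}-4-[(5S)-4,4-dimethyl-5-(3-oxobutyl)-4,5,6,7-tetrahydro-2-benzofuran-1-yl]-3-methylbut-2-enal
Conditions: PPTS (cat.), acetone/H2O (10:1), rt
Reagents that add atoms: water, O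
Why: Mild acid hydrolysis removes both dimethyl acetals (ketone and enal) while the silyl ether survives.

Step 9
Reactants: 17 keto enal
Product: 20 13-membered acetoxy ketone (chain CH(OTBS)–C(CH3)=CH–CH(OAc)–CH2–C(=O)–CH2–CH2 joining furan C-1 to ring C-5; E alkene; S at the acetoxy carbon), via lithium enolate 18 (not isolated), via lithium aldolate 19 (not isolated)
Conditions: LiN(i-Pr)2 (1.1 equiv), THF, slow addition of 17 (final 2 mM), −78 °C; then Ac2O, −78 → −20 °C
Reagents that add atoms: acetic anhydride, CC(=O)OC(C)=O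
Why: Kinetic enolisation of the methyl ketone on its methyl side and intramolecular aldol addition to the enal under high dilution close the 13-membered ring, the aldolate is trapped as the acetate before retro-aldol can occur, and the (S)-carbinol centre is expected from macrocyclic substrate control (lithium-chelated transition state on the ring periphery, relayed from the limonene-derived centre through the rigid ring A–furan unit), which is the least certain stereochemical element of the route.

Step 10
Reactants: 20 13-membered acetoxy ketone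
Product: 21 13-membered methylene acetate (20 with C(=CH2) in place of C(=O))
Conditions: Cp2Ti(μ-Cl)(μ-CH2)AlMe2 (Tebbe reagent), pyridine (cat.), THF/PhMe, −40 → 0 °C
Reagents that add atoms: Tebbe reagent, C[Al](C)C[Ti](Cl)(C1C=CC=C1)C1C=CC=C1
Why: Titanium-methylidene (Tebbe) olefination converts the ketone into the exocyclic methylene under non-basic conditions, so the β-acetoxy ketone does not eliminate and the acetate is not attacked at low temperature.

Step 11
Reactants: 21 13-membered methylene acetate
Product: 23 trans-hydroxy enone (24 with CH–OH in place of the ring C=O attached to the alkene carbon that bears C(CH3)2), via furylcarbinol 22 (not isolated)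
Conditions: Dy(OTf)3 (10 mol %), MeCN/H2O (5:1), 80 °C
Reagents that add atoms: water, O
Why: Piancatelli rearrangement: ionisation at the furylic carbon, addition of water to the free furan α-carbon, ring opening and thermally allowed conrotatory 4π-electrocyclisation of the pentadienyl cation form the five-membered carbocycle transannularly as the trans-4-hydroxy-5-alkenylcyclopentenone, the bridging chain forcing the new C–C bond onto the face of the limonene-derived side chain while both silyloxy epimers converge through the common cation.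

Step 12
Reactants: 23 trans-hydroxy enone
Product: 24 Cespitularin K
Conditions: Dess–Martin periodinane, CH2Cl2, 0 °C → rt
Reagents that add atoms: none
Why: Dess–Martin oxidation of the allylic carbinol gives the cyclopent-4-ene-1,3-dione, and the acidic C–H between the two carbonyls rests in the only configuration the 12-membered bridge allows (cis to the ring-A side chain, thermodynamic control by the limonene-derived centre).

## Compound list

1 | (+)-limonene 1,2-oxide, (4R)-1-methyl-4-(prop-1-en-2-yl)-7-oxabicyclo[4.1.0]heptane, cis/trans mixture | CC12CC[C@H](CC1O2)C(C)=C | starting material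
2 | (4R)-p-menth-8-ene-1,2-diol | CC1(O)CC[C@H](CC1O)C(C)=C | intermediate
3 | (3R)-6-oxo-3-(prop-1-en-2-yl)heptanal | CC(=O)CC[C@H](CC=O)C(C)=C | intermediate
4 | (2E)-4,4-dimethoxybut-2-enal (fumaraldehyde mono(dimethyl acetal)) | COC(OC)/C=C/C=O | starting material
5 | (4R)-2-(dimethoxymethyl)-6-hydroxy-3,3-dimethyl-4-(3-oxobutyl)cyclohexane-1-carbaldehyde (epimers at C-1, C-2, C-6) | CC(=O)CC[C@@H]1CC(O)C(C=O)C(C(OC)OC)C1(C)C | intermediate
6 | methanesulfonate of 5 | CC(=O)CC[C@@H]1CC(OS(C)(=O)=O)C(C=O)C(C(OC)OC)C1(C)C | intermediate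
7 | (4R)-6-(dimethoxymethyl)-5,5-dimethyl-4-(3-oxobutyl)cyclohex-1-ene-1-carbaldehyde | CC(=O)CC[C@@H]1CC=C(C=O)C(C(OC)OC)C1(C)C | intermediate
8 | 4-[(1R)-5-(dimethoxymethyl)-4-(hydroxymethyl)-6,6-dimethylcyclohex-3-en-1-yl]butan-2-one | CC(=O)CC[C@@H]1CC=C(CO)C(C(OC)OC)C1(C)C | intermediate
9 | 4-[(5S)-4,4-dimethyl-4,5,6,7-tetrahydro-2-benzofuran-5-yl]butan-2-one | CC(=O)CC[C@@H]1CCc2cocc2C1(C)C | intermediate
10 | (5S)-5-(3,3-dimethoxybutyl)-4,4-dimethyl-4,5,6,7-tetrahydro-2-benzofuran | COC(C)(OC)CC[C@@H]1CCc2cocc2C1(C)C | intermediate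
11 | 2,2-dimethoxyacetaldehyde | COC(OC)C=O | starting material
12 | 2-(triphenylphosphoranylidene)propanal | CC(C=O)=P(c1ccccc1)(c1ccccc1)c1ccccc1 | starting material
13 | (2E)-4,4-dimethoxy-2-methylbut-2-enal | COC(OC)/C=C(\C)C=O | intermediate
14 | [(5S)-5-(3,3-dimethoxybutyl)-4,4-dimethyl-4,5,6,7-tetrahydro-2-benzofuran-1-yl]lithium | COC(C)(OC)CC[C@@H]1CCc2c([Li])occ2C1(C)C | intermediate
15 | lithium (2E)-1-[(5S)-5-(3,3-dimethoxybutyl)-4,4-dimethyl-4,5,6,7-tetrahydro-2-benzofuran-1-yl]-4,4-dimethoxy-2-methylbut-2-en-1-olate | COC(C)(OC)CC[C@@H]1CCc2c(C([O-])/C(C)=C/C(OC)OC)occ2C1(C)C.[Li+] | intermediate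
16 | tert-butyl{[(2E)-1-[(5S)-5-(3,3-dimethoxybutyl)-4,4-dimethyl-4,5,6,7-tetrahydro-2-benzofuran-1-yl]-4,4-dimethoxy-2-methylbut-2-en-1-yl]oxy}dimethylsilane (carbinol epimers) | COC(C)(OC)CC[C@@H]1CCc2c(C(O[Si](C)(C)C(C)(C)C)/C(C)=C/C(OC)OC)occ2C1(C)C | intermediate
17 | (2E)-4-{[tert-butyl(dimethyl)silyl]oxy}-4-[(5S)-4,4-dimethyl-5-(3-oxobutyl)-4,5,6,7-tetrahydro-2-benzofuran-1-yl]-3-methylbut-2-enal | CC(=O)CC[C@@H]1CCc2c(C(O[Si](C)(C)C(C)(C)C)/C(C)=C/C=O)occ2C1(C)C | intermediate
18 | lithium enolate of 17 (methyl side of the ketone) | [Li+].[O-]C(=C)CC[C@@H]1CCc2c(C(O[Si](C)(C)C(C)(C)C)/C(C)=C/C=O)occ2C1(C)C | intermediate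
19 | lithium aldolate of the 13-membered ring, (S)-alkoxide | O=C1CC[C@@H]2CCc3c(C2(C)C)coc3C(O[Si](C)(C)C(C)(C)C)/C(C)=C/[C@@H]([O-])C1.[Li+] | intermediate
20 | 13-membered acetoxy ketone: chain CH(OTBS)–C(CH3)=CH–CH(OAc)–CH2–C(=O)–CH2–CH2 joining furan C-1 to ring C-5 of the 4,4-dimethyl-4,5,6,7-tetrahydro-2-benzofuran; E alkene; S at the acetoxy carbon; ring methine as in 10 | O=C1CC[C@@H]2CCc3c(C2(C)C)coc3C(O[Si](C)(C)C(C)(C)C)/C(C)=C/[C@@H](OC(C)=O)C1 | intermediate
21 | 13-membered methylene acetate: 20 with C(=CH2) in place of C(=O) | C=C1CC[C@@H]2CCc3c(C2(C)C)coc3C(O[Si](C)(C)C(C)(C)C)/C(C)=C/[C@@H](OC(C)=O)C1 | intermediate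
22 | furylcarbinol: 21 with OH in place of OTBS | C=C1CC[C@@H]2CCc3c(C2(C)C)coc3C(O)/C(C)=C/[C@@H](OC(C)=O)C1 | intermediate
23 | trans-hydroxy enone: 24 with (R)-CH–OH in place of the ring C=O attached to the alkene carbon bearing C(CH3)2; OH trans to the alkenyl chain on the neighbouring carbon | C=C1CC[C@@H]2CCC3=C([C@H](O)[C@H](C3=O)/C(C)=C/[C@@H](OC(C)=O)C1)C2(C)C | intermediate
24 | Cespitularin K | C=C1CC[C@@H]2CCC3=C(C(=O)[C@H](C3=O)/C(C)=C/[C@@H](OC(C)=O)C1)C2(C)C | target

## Step count and risks

Total: 12 steps. Longest linear sequence: 11 steps (steps 1 to 5 and 7 to 12 from 1); step 6 makes the C5 enal.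

Most likely to fail:

Step 2 (annulation). A tertiary radical must add to a β-substituted enal, and the enolate must undergo aldol addition before it is protonated. The fallback sets out from 3 and uses the unhindered cyclic acceptor furan-2(5H)-one under the same Fe(acac)3/PhSiH3 conditions. This gives the hydroxy lactone (5R)-7-hydroxy-4,4-dimethyl-5-(3-oxobutyl)hexahydro-2-benzofuran-1(3H)-one F1. Dehydration (MsCl, Et3N) gives the alkylidene lactone F2. RhCl3·3H2O in EtOH at 80 °C moves the double bond into the lactone ring to give the fused butenolide F3. The ketone is masked (HC(OMe)3, MeOH, PPTS) as the dimethyl ketal F4. Reduction with i-Bu2AlH at −78 °C and dehydration of the lactol (MsCl, Et3N) returns to the route at 10.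

Step 9 (macro-aldol). The ring closure may be low-yielding, and the configuration at the new carbinol is not secured by precedent. The fallback sets out from 17: the aldolate is quenched with AcOH instead of Ac2O. If the epimeric (R)-hydroxy ketone F5 is the main product, it is methylenated with the Tebbe reagent to the epimeric methylene alcohol F6. The acetate is then introduced with inversion by a Mitsunobu reaction (AcOH, PPh3, DIAD, PhMe, 0 °C), which returns to the route at 21.

Step 11 (Piancatelli rearrangement). The electrocyclisation has to occur transannularly on a 3,4-fused furan, and the allylic acetate may ionise. The fallback sets out from 21: ionic reduction (Et3SiH, BF3·OEt2, CH2Cl2, −78 °C) removes the silyloxy group to give the 2-alkylfuran F7. Singlet-oxygen [4+2] cycloaddition (O2, hν, rose bengal, MeOH, 0 °C), reduction of the endoperoxide with Me2S and Et3N-mediated intramolecular aldol give the hydroxy enone F8 as carbinol epimers. Both epimers are oxidised under the step 12 conditions, so the fallback returns to the route at 24.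

## Further compounds

F1 | step 2 | (5R)-7-hydroxy-4,4-dimethyl-5-(3-oxobutyl)hexahydro-2-benzofuran-1(3H)-one | CC(=O)CC[C@@H]1CC(O)C2C(=O)OCC2C1(C)C
F2 | step 2 | (5R)-4,4-dimethyl-5-(3-oxobutyl)-3a,4,5,6-tetrahydro-2-benzofuran-1(3H)-one | CC(=O)CC[C@@H]1CC=C2C(=O)OCC2C1(C)C
F3 | step 2 | (5S)-4,4-dimethyl-5-(3-oxobutyl)-4,5,6,7-tetrahydro-2-benzofuran-1(3H)-one | CC(=O)CC[C@@H]1CCC2=C(COC2=O)C1(C)C
F4 | step 2 | (5S)-5-(3,3-dimethoxybutyl)-4,4-dimethyl-4,5,6,7-tetrahydro-2-benzofuran-1(3H)-one | COC(C)(OC)CC[C@@H]1CCC2=C(COC2=O)C1(C)C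
F5 | step 9 | 13-membered hydroxy ketone, (R)-carbinol epimer (20 with (R)-CH–OH in place of (S)-CH–OAc) | O=C1CC[C@@H]2CCc3c(C2(C)C)coc3C(O[Si](C)(C)C(C)(C)C)/C(C)=C/[C@H](O)C1
F6 | step 9 | 13-membered methylene alcohol, (R)-carbinol epimer | C=C1CC[C@@H]2CCc3c(C2(C)C)coc3C(O[Si](C)(C)C(C)(C)C)/C(C)=C/[C@H](O)C1
F7 | step 11 | 2-alkylfuran macrocycle: 21 with CH2 in place of CH(OTBS) | C=C1CC[C@@H]2CCc3c(C2(C)C)coc3C/C(C)=C/[C@@H](OC(C)=O)C1
F8 | step 11 | hydroxy enone, carbinol epimers of 23 | C=C1CC[C@@H]2CCC3=C(C(O)[C@H](C3=O)/C(C)=C/[C@@H](OC(C)=O)C1)C2(C)C
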